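**Plan**

- Retrosynthesis: the lactone is opened at C3–C4 (with a benzyl carboxylate helper on C3). Then the O1–C2 aryl ester, the C4–C4a bond between ring A and the benzylic carbon, and the C8–acyl bond are cut, down to phloroglucinol.
- Forward: phloroglucinol is C-acylated and O-benzylated at O5 and O7, so the one free hydroxyl is the future O1. It is iodinated ortho to that hydroxyl and cross-coupled with the ring B benzyl unit. O1 is then malonylated, ring B is desilylated, the lactone ring is closed oxidatively, and the helpers are removed.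
- Enabling feature: C4 is a diarylmethane carbon para to the free phenol OH of ring B (and ortho/para to O5 and O7 of ring A). Two-electron oxidation turns it into a para-quinone methide that the malonate carbon tethered through O1 reaches in a six-membered closure.
- Stereochemistry: the single stereocentre C4 (S) is set in that ring closure by a chiral Cu(OTf)2–bisoxazoline complex bound to the malonate. The extra centre at C3 disappears on decarboxylation.

Key step: step 7

Remark: benzylic chloride 8 is treated as a purchasable building block. Locants O1 to C8a are those of the chroman-2-one target; ring A is its benzo ring and ring B the 4-hydroxyphenyl ring.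

**Route**

Step 1
Reactants: 1 phloroglucinol; 2 3-phenylpropanoyl chloride
Product: 3 3-phenyl-1-(2,4,6-trihydroxyphenyl)propan-1-one
Conditions: AlCl3 (4 equiv), PhNO2/CH2Cl2, 0 to 60 °C; aq HCl work-up
Reagents that add atoms: 3-phenylpropanoyl chloride (2), O=C(Cl)CCc1ccccc1
Why: Friedel–Crafts acylation of the threefold-activated, symmetrical arene should give a single mono-ketone, because the first acyl group deactivates the ring towards a second acylation.

Step 2
Reactants: 3 3-phenyl-1-(2,4,6-trihydroxyphenyl)propan-1-one; 4 benzyl bromide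
Product: 5 1-[2,4-bis(benzyloxy)-6-hydroxyphenyl]-3-phenylpropan-1-one
Conditions: BnBr (2.1 equiv), K2CO3 (2.2 equiv), DMF, 0 to 20 °C
Reagents that add atoms: benzyl bromide (4), BrCc1ccccc1
Why: Williamson etherification with two equivalents of halide alkylates the para hydroxyl and one ortho hydroxyl, while the remaining ortho hydroxyl is held in a hydrogen bond to the ketone and stays free, the usual outcome for 2,4,6-trihydroxyaryl ketones.

Step 3
Reactants: 5 1-[2,4-bis(benzyloxy)-6-hydroxyphenyl]-3-phenylpropan-1-one; 6 N-iodosuccinimide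
Product: 7 1-[4,6-bis(benzyloxy)-2-hydroxy-3-iodophenyl]-3-phenylpropan-1-one
Conditions: NIS (1.05 equiv), TFA (cat.), MeCN, 0 °C, dark
Reagents that add atoms: N-iodosuccinimide (6), O=C1CCC(=O)N1I
Why: Electrophilic aromatic iodination is directed ortho to the free, chelated hydroxyl (the CH between OH and OBn), the established preference of 2-hydroxy-4,6-dialkoxyaryl ketones, which places the halogen on the future C4a.

Step 4
Reactants: 7 1-[4,6-bis(benzyloxy)-2-hydroxy-3-iodophenyl]-3-phenylpropan-1-one; 8 tert-butyl[4-(chloromethyl)phenoxy]dimethylsilane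
Product: 10 1-[4,6-bis(benzyloxy)-3-{4-[(tert-butyldimethylsilyl)oxy]benzyl}-2-hydroxyphenyl]-3-phenylpropan-1-one, via benzylic zinc chloride 9 (not isolated)
Conditions: 8, Zn dust, LiCl, THF, 25 °C; then 7 (9 in 2.5 equiv), Pd(OAc)2 (2 mol%), SPhos (4 mol%), THF, 25 to 50 °C
Reagents that add atoms: tert-butyl[4-(chloromethyl)phenoxy]dimethylsilane (8, delivered as zinc reagent 9), CC(C)(C)[Si](C)(C)Oc1ccc(CCl)cc1
Why: Negishi cross-coupling of the aryl iodide with a benzylic zinc chloride made by LiCl-assisted zinc insertion; the Pd/SPhos catalyst couples di-ortho-substituted aryl halides, the zinc reagent leaves the ketone untouched, and its excess covers the equivalent that the phenol protonates.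

Step 5
Reactants: 10 1-[4,6-bis(benzyloxy)-3-{4-[(tert-butyldimethylsilyl)oxy]benzyl}-2-hydroxyphenyl]-3-phenylpropan-1-one; 11 3-(benzyloxy)-3-oxopropanoic acid (mono-benzyl malonate)
Product: 12 benzyl 3,5-bis(benzyloxy)-2-{4-[(tert-butyldimethylsilyl)oxy]benzyl}-6-(3-phenylpropanoyl)phenyl malonate
Conditions: 11 (1.5 equiv), DCC (1.5 equiv), DMAP (0.1 equiv), CH2Cl2, 0 to 20 °C
Reagents that add atoms: mono-benzyl malonate (11), O=C(O)CC(=O)OCc1ccccc1
Why: Steglich esterification, in which the carbodiimide activates the malonic half ester (O-acylisourea or the derived acyl ketene) to a small electrophile that acylates the hindered O1 hydroxyl, the only free OH in 10.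

Step 6
Reactants: 12 benzyl 3,5-bis(benzyloxy)-2-{4-[(tert-butyldimethylsilyl)oxy]benzyl}-6-(3-phenylpropanoyl)phenyl malonate
Product: 13 benzyl 3,5-bis(benzyloxy)-2-(4-hydroxybenzyl)-6-(3-phenylpropanoyl)phenyl malonate
Conditions: HF·pyridine, THF/pyridine, 0 to 20 °C
Reagents that add atoms: none
Why: Fluoride cleavage of the aryl silyl ether under buffered, weakly acidic conditions, which leave the activated aryl malonate and the benzyl ethers intact and uncover the ring B phenol needed for the oxidation.

Step 7
Reactants: 13 benzyl 3,5-bis(benzyloxy)-2-(4-hydroxybenzyl)-6-(3-phenylpropanoyl)phenyl malonate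
Product: 15 benzyl (3S,4S)-5,7-bis(benzyloxy)-4-(4-hydroxyphenyl)-2-oxo-8-(3-phenylpropanoyl)chromane-3-carboxylate (3,4-trans), via para-quinone methide 14 (not isolated)
Conditions: Cu(OTf)2 (10 mol%), chiral Ph-BOX (12 mol%), DDQ (1.0 equiv, added slowly), CH2Cl2 (0.02 M), −30 °C
Reagents that add atoms: none
Why: Proposed new method: DDQ abstracts hydride from C4, the only CH2 that is doubly benzylic and para to a free phenol OH, and loss of the phenol proton gives para-quinone methide 14; the Cu(OTf)2–bisoxazoline complex binds the aryl benzyl malonate through both carbonyl oxygens, the DDQH anion deprotonates it, and the copper enolate adds 1,6 to the methide carbon, forming C3–C4 and re-aromatising ring B. The closest known reaction type is the DDQ-mediated enantioselective cross-dehydrogenative coupling of benzylic C–H bonds of electron-rich arylmethanes with malonates under divalent copper–bisoxazoline catalysis, here run intramolecularly through an aryl ester tether onto a phenol-derived quinone methide. The lactone ring closes 6-exo-trig, since the methide carbon lies inside the new ring and the other end of the attacked exocyclic C=C outside it. C4 is set under catalyst control: the oxazoline phenyl groups leave one enolate face open, and the chair-like closure with the quinone methide ring anti to the C3 ester then defines the attacked face of C4, the ligand enantiomer being chosen to give S; C3 should settle as the 3,4-trans epimer and is deleted in step 8. The step needs site selectivity in the oxidation and a preference of the enolate for the methide over the C8 ketone six atoms away: the first is secured because every other oxygen of 13 is benzylated or acylated, the second by the low electrophilicity of the hindered, alkoxy-deactivated aryl ketone.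

Step 8
Reactants: 15 benzyl (3S,4S)-5,7-bis(benzyloxy)-4-(4-hydroxyphenyl)-2-oxo-8-(3-phenylpropanoyl)chromane-3-carboxylate
Product: 17 (4S)-5,7-dihydroxy-4-(4-hydroxyphenyl)-8-(3-phenylpropanoyl)chroman-2-one, via carboxylic acid 16 (not isolated)
Conditions: H2 (1 atm), 10% Pd/C, EtOAc/THF, 20 °C; filter; then toluene, 70 °C
Reagents that add atoms: none
Why: Hydrogenolysis over Pd/C cleaves the two aryl benzyl ethers and the benzyl ester, and the resulting 2-oxochromane-3-carboxylic acid, a malonic half acid, loses CO2 on gentle warming through the cyclic six-membered transition state without touching C4.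

**Compound list**

1 | phloroglucinol (benzene-1,3,5-triol) | Oc1cc(O)cc(O)c1 | starting material
2 | 3-phenylpropanoyl chloride | O=C(Cl)CCc1ccccc1 | starting material
3 | 3-phenyl-1-(2,4,6-trihydroxyphenyl)propan-1-one | O=C(CCc1ccccc1)c1c(O)cc(O)cc1O | intermediate
4 | benzyl bromide | BrCc1ccccc1 | starting material
5 | 1-[2,4-bis(benzyloxy)-6-hydroxyphenyl]-3-phenylpropan-1-one | O=C(CCc1ccccc1)c1c(O)cc(OCc2ccccc2)cc1OCc1ccccc1 | intermediate
6 | N-iodosuccinimide | O=C1CCC(=O)N1I | starting material
7 | 1-[4,6-bis(benzyloxy)-2-hydroxy-3-iodophenyl]-3-phenylpropan-1-one | O=C(CCc1ccccc1)c1c(O)c(I)c(OCc2ccccc2)cc1OCc1ccccc1 | intermediate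
8 | tert-butyl[4-(chloromethyl)phenoxy]dimethylsilane | CC(C)(C)[Si](C)(C)Oc1ccc(CCl)cc1 | starting material
9 | {4-[(tert-butyldimethylsilyl)oxy]benzyl}zinc chloride | CC(C)(C)[Si](C)(C)Oc1ccc(C[Zn]Cl)cc1 | intermediate
10 | 1-[4,6-bis(benzyloxy)-3-{4-[(tert-butyldimethylsilyl)oxy]benzyl}-2-hydroxyphenyl]-3-phenylpropan-1-one | CC(C)(C)[Si](C)(C)Oc1ccc(Cc2c(O)c(C(=O)CCc3ccccc3)c(OCc3ccccc3)cc2OCc2ccccc2)cc1 | intermediate
11 | 3-(benzyloxy)-3-oxopropanoic acid (mono-benzyl malonate) | O=C(O)CC(=O)OCc1ccccc1 | starting material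
12 | benzyl 3,5-bis(benzyloxy)-2-{4-[(tert-butyldimethylsilyl)oxy]benzyl}-6-(3-phenylpropanoyl)phenyl malonate | CC(C)(C)[Si](C)(C)Oc1ccc(Cc2c(OC(=O)CC(=O)OCc3ccccc3)c(C(=O)CCc3ccccc3)c(OCc3ccccc3)cc2OCc2ccccc2)cc1 | intermediate
13 | benzyl 3,5-bis(benzyloxy)-2-(4-hydroxybenzyl)-6-(3-phenylpropanoyl)phenyl malonate | Oc1ccc(Cc2c(OC(=O)CC(=O)OCc3ccccc3)c(C(=O)CCc3ccccc3)c(OCc3ccccc3)cc2OCc2ccccc2)cc1 | intermediate
14 | benzyl 3,5-bis(benzyloxy)-2-[(4-oxocyclohexa-2,5-dien-1-ylidene)methyl]-6-(3-phenylpropanoyl)phenyl malonate (para-quinone methide) | O=C1C=CC(=Cc2c(OC(=O)CC(=O)OCc3ccccc3)c(C(=O)CCc3ccccc3)c(OCc3ccccc3)cc2OCc2ccccc2)C=C1 | intermediate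
15 | benzyl (3S,4S)-5,7-bis(benzyloxy)-4-(4-hydroxyphenyl)-2-oxo-8-(3-phenylpropanoyl)chromane-3-carboxylate (3,4-trans) | O=C1[C@H](C(=O)OCc3ccccc3)[C@@H](c2ccc(O)cc2)c2c(OCc3ccccc3)cc(OCc3ccccc3)c(C(=O)CCc3ccccc3)c2O1 | intermediate
16 | (3S,4S)-5,7-dihydroxy-4-(4-hydroxyphenyl)-2-oxo-8-(3-phenylpropanoyl)chromane-3-carboxylic acid | O=C1[C@H](C(=O)O)[C@@H](c2ccc(O)cc2)c2c(O)cc(O)c(C(=O)CCc3ccccc3)c2O1 | intermediate
17 | (4S)-5,7-dihydroxy-4-(4-hydroxyphenyl)-8-(3-phenylpropanoyl)chroman-2-one | O=C1C[C@@H](c2ccc(O)cc2)c2c(O)cc(O)c(C(=O)CCc3ccccc3)c2O1 | target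

**Summary and risks**

Total step count: 8. Longest linear sequence: 8 steps (1 to 17).

Steps most likely to fail:

Step 7. What may go wrong: poor facial control in the ring closure, or loss of the quinone methide to over-oxidation and intermolecular capture while the aryl ester turns into the s-trans rotamer that closure requires. Fallback on known chemistry, setting out from 7 and returning at 17: Mizoroki–Heck coupling of 7 with methyl acrylate (Pd(OAc)2, P(o-tol)3, Et3N, DMF, 100 °C) should give methyl (E)-3-[4,6-bis(benzyloxy)-2-hydroxy-3-(3-phenylpropanoyl)phenyl]prop-2-enoate F1. Irradiation at 365 nm in MeCN (E to Z isomerisation, then spontaneous lactonisation) should give the coumarin 5,7-bis(benzyloxy)-8-(3-phenylpropanoyl)-2H-chromen-2-one F2. Rhodium-catalysed asymmetric 1,4-addition of 4-(benzyloxy)phenylboronic acid (Rh(acac)(C2H4)2, (S)-SEGPHOS chosen by analogy with the parent coumarin series, dioxane/H2O, 60 °C), the standard enantioselective entry to 4-arylchroman-2-ones, should give (4S)-5,7-bis(benzyloxy)-4-[4-(benzyloxy)phenyl]-8-(3-phenylpropanoyl)chroman-2-one F3. Hydrogenolysis (H2, Pd/C, EtOAc) then returns to the route at target 17.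

Step 3. What may go wrong: iodination at the other open ring position (between the two benzyloxy groups) or double iodination. Fallback, setting out from 5 and returning at 10: magnesium-phenoxide-directed ortho-formylation of 5 (MgCl2, Et3N, paraformaldehyde, MeCN, reflux), which can only functionalise the carbon ortho to the single free OH, should give 4,6-bis(benzyloxy)-2-hydroxy-3-(3-phenylpropanoyl)benzaldehyde F4. Addition of 4-[(tert-butyldimethylsilyl)oxy]phenylmagnesium bromide (2.2 equiv, THF, −78 °C; the aldehyde reacts ahead of the chelated ketone) should give the racemic carbinol 1-[4,6-bis(benzyloxy)-3-{(4-[(tert-butyldimethylsilyl)oxy]phenyl)(hydroxy)methyl}-2-hydroxyphenyl]-3-phenylpropan-1-one F5. Ionic hydrogenation (Et3SiH, TFA, CH2Cl2, −20 °C) through the ortho-quinone methide then gives diarylmethane 10.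

Step 8. What may go wrong: partial loss of configuration at C4 through reversible C3–C4 heterolysis of the free triphenolic acid on warming, and over-reduction of the aryl ketone during hydrogenolysis. Fallback, setting out from 15 and returning at 17, which separates the operations and avoids H2 at the end: selective cleavage of the benzyl ester with Pd(OAc)2, Et3SiH and Et3N in CH2Cl2 (aryl benzyl ethers are retained) should give (3S,4S)-5,7-bis(benzyloxy)-4-(4-hydroxyphenyl)-2-oxo-8-(3-phenylpropanoyl)chromane-3-carboxylic acid F6. Decarboxylation at 50–60 °C in toluene, with ring A still protected, should give (4S)-5,7-bis(benzyloxy)-4-(4-hydroxyphenyl)-8-(3-phenylpropanoyl)chroman-2-one F7. Non-reductive debenzylation with BCl3 and pentamethylbenzene in CH2Cl2 at −78 °C then gives 17.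

**Further compounds**

F1 | step 7 | methyl (E)-3-[4,6-bis(benzyloxy)-2-hydroxy-3-(3-phenylpropanoyl)phenyl]prop-2-enoate | COC(=O)/C=C/c1c(O)c(C(=O)CCc2ccccc2)c(OCc2ccccc2)cc1OCc1ccccc1
F2 | step 7 | 5,7-bis(benzyloxy)-8-(3-phenylpropanoyl)-2H-chromen-2-one | O=C1C=Cc2c(OCc3ccccc3)cc(OCc3ccccc3)c(C(=O)CCc3ccccc3)c2O1
F3 | step 7 | (4S)-5,7-bis(benzyloxy)-4-[4-(benzyloxy)phenyl]-8-(3-phenylpropanoyl)chroman-2-one | O=C1C[C@@H](c2ccc(OCc3ccccc3)cc2)c2c(OCc3ccccc3)cc(OCc3ccccc3)c(C(=O)CCc3ccccc3)c2O1
F4 | step 3 | 4,6-bis(benzyloxy)-2-hydroxy-3-(3-phenylpropanoyl)benzaldehyde | O=Cc1c(O)c(C(=O)CCc2ccccc2)c(OCc2ccccc2)cc1OCc1ccccc1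
F5 | step 3 | 1-[4,6-bis(benzyloxy)-3-{(4-[(tert-butyldimethylsilyl)oxy]phenyl)(hydroxy)methyl}-2-hydroxyphenyl]-3-phenylpropan-1-one (racemic) | CC(C)(C)[Si](C)(C)Oc1ccc(C(O)c2c(O)c(C(=O)CCc3ccccc3)c(OCc3ccccc3)cc2OCc2ccccc2)cc1
F6 | step 8 | (3S,4S)-5,7-bis(benzyloxy)-4-(4-hydroxyphenyl)-2-oxo-8-(3-phenylpropanoyl)chromane-3-carboxylic acid | O=C1[C@H](C(=O)O)[C@@H](c2ccc(O)cc2)c2c(OCc3ccccc3)cc(OCc3ccccc3)c(C(=O)CCc3ccccc3)c2O1
F7 | step 8 | (4S)-5,7-bis(benzyloxy)-4-(4-hydroxyphenyl)-8-(3-phenylpropanoyl)chroman-2-one | O=C1C[C@@H](c2ccc(O)cc2)c2c(OCc3ccccc3)cc(OCc3ccccc3)c(C(=O)CCc3ccccc3)c2O1
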